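## Retrosynthetic overview

1. Numbering used throughout: vinyl C1=C2, carbinol C3, C4, C5, quaternary C6, C7, C8, ketone C9, C10, C11, quaternary C12 (CH3), C13 (CH–CH3), C14 (CH–OAc), C15, C16 (CH–CH3). Ring A = C6–C7–C8–C9–C10–C11, ring B = C8–C9–C10–C11–C12–C13 (A and B make the bicyclo[2.2.2]octanone), ring C = C6–C11–C12–C14–C15–C16.
2. End game: C14–OAc from a C14 ketone (dissolving-metal reduction, acetylation); C16–CH3 by cuprate addition to a C15=C16 enone; the C9 ketone is carried as its silyl enol ether and the C3 alcohol as a silyl ether.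
3. Key disconnection: C15=C16 by Knoevenagel condensation of a C16 aldehyde with a C15 active methylene and, in the same operation, C11–C12 plus C8–C13 by intramolecular Diels–Alder reaction. A monocyclic ring A aldehyde and an acyclic keto ester give rings C and B at once, with C8, C11, C12 and C13 relayed from C6.
4. Enabling feature: the C14 carbonyl carbon lies between C12 and C15, and C16 is a one-carbon branch on the quaternary C6 next to C11. The bridge C16–C15–C14 of ring C is therefore a three-atom tether that delivers a C14-activated C12=C13 alkene to the C8=C9(O)–C10=C11 diene of ring A, whose 2-oxy group is the C9 ketone oxygen.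
5. Ring A comes from an enantioselective Diels–Alder reaction of a 2-substituted acrolein (sets C6), itself made from (S)-linalool (brings C3). Order of ring formation: A, then C and B together.

Key step: step 8

Assumption: (S)-linalool of high enantiomeric purity is taken as purchasable, and the enantiomer of the step 5 diol catalyst that gives the C6 configuration drawn for 9 is to be assigned by a test reaction.

## Route

Step 1
Reactants: 1 (S)-(+)-linalool
Product: 2 triethyl{[(3S)-3,7-dimethylocta-1,6-dien-3-yl]oxy}silane
Conditions: TESOTf, 2,6-lutidine, CH2Cl2, −78 to 0 °C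
Reagents that add atoms: triethylsilyl triflate, CC[Si](CC)(CC)OS(=O)(=O)C(F)(F)F
Why: Silyl ether protection of the hindered tertiary allylic alcohol with the silyl triflate; no stereocentre is touched, so C3 is carried over from the chiral pool.

Step 2
Reactants: 2 triethyl{[(3S)-3,7-dimethylocta-1,6-dien-3-yl]oxy}silane
Product: 3 (4S)-4-methyl-4-(triethylsilyloxy)hex-5-enal
Conditions: O3 (1 equiv, indicator end point), CH2Cl2/MeOH, −78 °C; then Me2S
Reagents that add atoms: ozone, [O-][O+]=O
Why: Ozonolysis with reductive work-up; the electron-rich trisubstituted alkene should react far faster than the hindered monosubstituted vinyl group, so only the former is cleaved.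

Step 3
Reactants: 3 (4S)-4-methyl-4-(triethylsilyloxy)hex-5-enal
Product: 5 (5S)-5-methyl-5-(triethylsilyloxy)hept-6-enal, via enol ether 4 (not isolated)
Conditions: Ph3P(CH2OMe)Cl, KHMDS, THF, 0 °C; then 5% aq. oxalic acid, THF, 23 °C
Reagents that add atoms: (methoxymethyl)triphenylphosphonium chloride, COC[P+](c1ccccc1)(c1ccccc1)c1ccccc1.[Cl-]; water, O
Why: Wittig methoxymethylenation followed by mild hydrolysis of the enol ether (one-carbon aldehyde homologation); the tertiary silyl ether should survive the brief weak acid.

Step 4
Reactants: 5 (5S)-5-methyl-5-(triethylsilyloxy)hept-6-enal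
Product: 6 (5S)-5-methyl-2-methylidene-5-(triethylsilyloxy)hept-6-enal
Conditions: CH2O (37% aq.), pyrrolidine (10 mol %), EtCO2H (10 mol %), i-PrOH, 45 °C
Reagents that add atoms: formaldehyde, C=O
Why: Amine-catalysed α-methylenation (Mannich condensation and elimination) of an unbranched aldehyde gives the 2-substituted acrolein; no stereocentre is formed.

Step 5
Reactants: 6 (5S)-5-methyl-2-methylidene-5-(triethylsilyloxy)hept-6-enal, 7 (E)-1-(dimethylamino)-3-(tert-butyldimethylsilyloxy)buta-1,3-diene
Product: 9 (1R)-1-[(3S)-3-methyl-3-(triethylsilyloxy)pent-4-en-1-yl]-4-oxocyclohex-2-ene-1-carbaldehyde, via amino silyl enol ether cycloadduct 8 (not isolated)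
Conditions: 1-naphthyl-TADDOL (20 mol %, whichever enantiomer leads to (1R)-9), PhMe, −80 to −40 °C; then 0.1 M HCl, THF, 0 °C
Reagents that add atoms: none
Why: Hydrogen-bond-catalysed enantioselective Diels–Alder reaction of the aminosiloxydiene with an α-substituted acrolein (the amino terminus bonds to the acrolein α-carbon), in which the chiral diol shields one face of the dienophile and so sets C6, followed by acid hydrolysis and β-elimination of dimethylamine to unveil the enone; the minor C6 epimer is a diastereomer and should be removable by chromatography.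

Step 6
Reactants: 9 (1R)-1-[(3S)-3-methyl-3-(triethylsilyloxy)pent-4-en-1-yl]-4-oxocyclohex-2-ene-1-carbaldehyde
Product: 10 (1R)-4-(tert-butyldimethylsilyloxy)-1-[(3S)-3-methyl-3-(triethylsilyloxy)pent-4-en-1-yl]cyclohexa-2,4-diene-1-carbaldehyde
Conditions: TBSOTf, Et3N (excess), CH2Cl2, 0 °C
Reagents that add atoms: tert-butyldimethylsilyl triflate, CC(C)(C)[Si](C)(C)OS(=O)(=O)C(F)(F)F
Why: Soft enolisation and O-silylation of the enone; only C8 carries acidic hydrogens because C6 is quaternary, so the cross-conjugated 2-silyloxy diene should form, and the non-enolisable aldehyde is left alone.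

Step 7
Reactants: 11 allyl acetate, 12 (E)-2-methylbut-2-enoyl chloride (tigloyl chloride)
Product: 13 allyl (E)-4-methyl-3-oxohex-4-enoate
Conditions: LiHMDS (2.1 equiv), 11 (2.1 equiv), THF, −78 °C; then 12 (1 equiv)
Reagents that add atoms: none
Why: Crossed Claisen acylation of the ester enolate by the acid chloride (the second equivalent of enolate deprotonates the product); the E alkene is not involved.

Step 8
Reactants: 10 (1R)-4-(tert-butyldimethylsilyloxy)-1-[(3S)-3-methyl-3-(triethylsilyloxy)pent-4-en-1-yl]cyclohexa-2,4-diene-1-carbaldehyde, 13 allyl (E)-4-methyl-3-oxohex-4-enoate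
Product: 15 tricyclic enone ester (3S,6S,8R,11S,12S,13R; C14 ketone; C15=C16 with CO2allyl on C15; C9–OTBS enol ether C9=C10; C3–OTES), via alkylidene keto ester 14 (not isolated)
Conditions: piperidine (20 mol %), AcOH (20 mol %), 4 Å MS, PhMe (0.02 M), 23 °C then 80 °C
Reagents that add atoms: none
Why: Piperidinium acetate condenses the non-enolisable C16 aldehyde of 10 with the C15 methylene of 13 (Knoevenagel condensation, new C15=C16 bond); the two alkylidene isomers should interconvert by reversible amine addition, and only the one with the C14 ketone cis to C6 can cyclise, so the pair funnels through it. In that isomer the bridge C16=C15–C14 holds the E-configured C12=C13 alkene, activated by the cross-conjugated C14 ketone, over the 2-silyloxy diene C8=C9–C10=C11, and a thermal intramolecular Diels–Alder reaction forms C11–C12 and C8–C13. The closest known reaction types are domino Knoevenagel/cycloaddition sequences and the intramolecular Diels–Alder reactions of cyclohexa-1,3-dienes that carry the dienophile on a three-atom tether at the sp3 carbon next to the diene, which give this tricyclic skeleton. Ring C closes as the six-membered tether ring through the C11–C12 bond (the dienophile carbonyl lies inside the tether), and ring B closes as the bicyclo[2.2.2]octene bridge of the [4+2] addition across C8 and C11. C8 and C11 are set by the diene face, which the C6 stereocentre dictates because the tether starts from C6; C12 is set by the tether (C14 must end up syn to C6); C13 is set by the E alkene geometry through suprafacial addition (the two methyl groups stay cis). The step needs the intramolecular cycloaddition to outrun intermolecular reactions of the alkylidene and loss of the silyl dienol ether; the short tether, the absence of any other feasible ring size, high dilution and water removal by molecular sieves should secure this.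

Step 9
Reactants: 15 tricyclic enone ester
Product: 16 tricyclic β-keto ester (3S,6S,8R,11S,12S,13R,16R; C16–CH3; C15–H/CO2allyl enolisable and drawn with the ester equatorial)
Conditions: Me2CuLi (from CuI and MeLi), Et2O, −78 to −40 °C; aq. NH4Cl
Reagents that add atoms: lithium dimethylcuprate, [Li+].C[Cu-]C
Why: Conjugate addition of a Gilman cuprate to the doubly activated alkylidene β-keto ester; the methyl group should enter C16 axially from the open top face of ring C, anti to the C6–C7 bond that shields the bottom face, which gives 16R, and the C9 silyl enol ether is inert.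

Step 10
Reactants: 16 tricyclic β-keto ester
Product: 17 tricyclic ketone (3S,6S,8R,11S,12S,13R,16R; C14 ketone; C15H2)
Conditions: Pd(PPh3)4 (5 mol %), morpholine, THF, 23 °C
Reagents that add atoms: none
Why: Palladium-catalysed deallylation of the allyl β-keto ester (Tsuji–Trost allyl transfer to morpholine) and spontaneous decarboxylation of the β-keto acid; C12 is quaternary and C16 is not α to a carbonyl, so no stereocentre is at risk.

Step 11
Reactants: 17 tricyclic ketone
Product: 18 tricyclic alcohol (3S,6S,8R,11S,12S,13R,14R,16R; C14–OH equatorial on ring C)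
Conditions: Li, NH3 (l), THF, MeOH, −78 °C; then NH4Cl
Reagents that add atoms: none
Why: Dissolving-metal reduction of the ketone passes through a configurationally mobile carbinyl anion and should give the thermodynamically preferred equatorial C14 alcohol (trans to the axial C16 methyl, 14R); the silyl enol ether, the silyl ether and the isolated alkenes should not be reduced.

Step 12
Reactants: 18 tricyclic alcohol
Product: 19 tricyclic acetate (C14–OAc; silyl groups retained)
Conditions: Ac2O, pyridine, DMAP (cat.), CH2Cl2, 23 °C
Reagents that add atoms: acetic anhydride, CC(=O)OC(C)=O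
Why: DMAP-catalysed acylation of the hindered secondary alcohol with retention at C14; the tertiary alcohol is silyl-protected.

Step 13
Reactants: 19 tricyclic acetate
Product: 20 target CNP0281208.1
Conditions: HF·pyridine, pyridine, THF, 0 to 23 °C
Reagents that add atoms: none
Why: Fluoride-mediated desilylation cleaves the silyl enol ether to the C9 ketone and the tertiary silyl ether to the C3 alcohol in one operation, under buffered conditions that should leave the acetate and the tertiary allylic alcohol intact; C10 becomes CH2, so no stereocentre is formed.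

## Compound list

1 | (S)-(+)-linalool, (3S)-3,7-dimethylocta-1,6-dien-3-ol | C=C[C@@](C)(O)CCC=C(C)C | starting material
2 | triethyl{[(3S)-3,7-dimethylocta-1,6-dien-3-yl]oxy}silane | C=C[C@@](C)(O[Si](CC)(CC)CC)CCC=C(C)C | intermediate
3 | (4S)-4-methyl-4-(triethylsilyloxy)hex-5-enal | C=C[C@@](C)(O[Si](CC)(CC)CC)CCC=O | intermediate
4 | (3S)-7-methoxy-3-methyl-3-(triethylsilyloxy)hepta-1,6-diene (E/Z mixture at the enol ether) | C=C[C@@](C)(O[Si](CC)(CC)CC)CCC=COC | intermediate (not isolated)
5 | (5S)-5-methyl-5-(triethylsilyloxy)hept-6-enal | C=C[C@@](C)(O[Si](CC)(CC)CC)CCCC=O | intermediate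
6 | (5S)-5-methyl-2-methylidene-5-(triethylsilyloxy)hept-6-enal | C=C[C@@](C)(O[Si](CC)(CC)CC)CCC(=C)C=O | intermediate
7 | (E)-1-(dimethylamino)-3-(tert-butyldimethylsilyloxy)buta-1,3-diene | CN(C)/C=C/C(=C)O[Si](C)(C)C(C)(C)C | starting material
8 | 4-(tert-butyldimethylsilyloxy)-2-(dimethylamino)-1-[(3S)-3-methyl-3-(triethylsilyloxy)pent-4-en-1-yl]cyclohex-3-ene-1-carbaldehyde (endo adduct, NMe2 cis to CHO) | C=C[C@@](C)(O[Si](CC)(CC)CC)CC[C@@]1(C=O)CCC(O[Si](C)(C)C(C)(C)C)=C[C@@H]1N(C)C | intermediate (not isolated)
9 | (1R)-1-[(3S)-3-methyl-3-(triethylsilyloxy)pent-4-en-1-yl]-4-oxocyclohex-2-ene-1-carbaldehyde | C=C[C@@](C)(O[Si](CC)(CC)CC)CC[C@@]1(C=O)CCC(=O)C=C1 | intermediate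
10 | (1R)-4-(tert-butyldimethylsilyloxy)-1-[(3S)-3-methyl-3-(triethylsilyloxy)pent-4-en-1-yl]cyclohexa-2,4-diene-1-carbaldehyde | C=C[C@@](C)(O[Si](CC)(CC)CC)CC[C@@]1(C=O)CC=C(O[Si](C)(C)C(C)(C)C)C=C1 | intermediate
11 | allyl acetate | CC(=O)OCC=C | starting material
12 | (E)-2-methylbut-2-enoyl chloride (tigloyl chloride) | C/C=C(\C)C(Cl)=O | starting material
13 | allyl (E)-4-methyl-3-oxohex-4-enoate | C/C=C(\C)C(=O)CC(=O)OCC=C | intermediate
14 | allyl (2E,4E)-2-{[(1R)-4-(tert-butyldimethylsilyloxy)-1-[(3S)-3-methyl-3-(triethylsilyloxy)pent-4-en-1-yl]cyclohexa-2,4-dien-1-yl]methylidene}-4-methyl-3-oxohex-4-enoate (ketone cis to the ring across C15=C16) | C=C[C@@](C)(O[Si](CC)(CC)CC)CC[C@@]1(/C=C(/C(=O)OCC=C)C(=O)/C(C)=C/C)CC=C(O[Si](C)(C)C(C)(C)C)C=C1 | intermediate (not isolated)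
15 | tricyclic enone ester: rings A, B and C closed; C9–OTBS enol ether (C9=C10); C14 ketone; C15=C16 with CO2allyl on C15; C3–OTES; (3S,6S,8R,11S,12S,13R) | C=C[C@@](C)(O[Si](CC)(CC)CC)CC[C@@]12C[C@H]3C(O[Si](C)(C)C(C)(C)C)=C[C@@H]1[C@](C)([C@@H]3C)C(=O)C(C(=O)OCC=C)=C2 | intermediate
16 | tricyclic β-keto ester: as 15 with C16–CH3 (16R) and C15–H/CO2allyl (enolisable; ester drawn equatorial) | C=C[C@@](C)(O[Si](CC)(CC)CC)CC[C@@]12C[C@H]3C(O[Si](C)(C)C(C)(C)C)=C[C@@H]1[C@](C)([C@@H]3C)C(=O)[C@@H](C(=O)OCC=C)[C@H]2C | intermediate
17 | tricyclic ketone: C14 ketone, C15H2, C16–CH3; C9–OTBS enol ether; C3–OTES; (3S,6S,8R,11S,12S,13R,16R) | C=C[C@@](C)(O[Si](CC)(CC)CC)CC[C@@]12C[C@H]3C(O[Si](C)(C)C(C)(C)C)=C[C@@H]1[C@](C)([C@@H]3C)C(=O)C[C@H]2C | intermediate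
18 | tricyclic alcohol: as 17 with C14–OH (14R, equatorial on ring C, trans to the C16 methyl) | C=C[C@@](C)(O[Si](CC)(CC)CC)CC[C@@]12C[C@H]3C(O[Si](C)(C)C(C)(C)C)=C[C@@H]1[C@](C)([C@@H]3C)[C@H](O)C[C@H]2C | intermediate
19 | tricyclic acetate: as 18 with C14–OAc | C=C[C@@](C)(O[Si](CC)(CC)CC)CC[C@@]12C[C@H]3C(O[Si](C)(C)C(C)(C)C)=C[C@@H]1[C@](C)([C@@H]3C)[C@H](OC(C)=O)C[C@H]2C | intermediate
20 | CNP0281208.1: C9 ketone, C14 acetate, C3 tertiary allylic alcohol; (3S,6S,8R,11S,12S,13R,14R,16R) in the numbering of the overview | C=C[C@@](C)(O)CC[C@@]12C[C@H]3C(=O)C[C@@H]1[C@](C)([C@@H]3C)[C@H](OC(C)=O)C[C@H]2C | target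

## Step count and risks

Total: 13 steps. Longest linear sequence: 12 steps (steps 1–6 and 8–13); step 7 is a one-step branch.

Steps most likely to fail:

Step 8 (key step). Possible failures are slow condensation at the hindered neopentyl aldehyde, protodesilylation of the silyl dienol ether under the buffered conditions, a [1,5]-hydrogen shift of the diene on heating, and intermolecular reaction of the alkylidene before it cyclises. The fallback sets out from 10 and returns at 17; it gives up the domino and the ester. The kinetic lithium enolate of commercial (E)-3-methylpent-3-en-2-one (LDA, THF, −78 °C) is added to the aldehyde of 10 to give the aldol adduct F1 (both C16 epimers), in which the dienophile hangs on an sp3 tether. Heating in toluene (BHT, 110–140 °C) effects the intramolecular Diels–Alder reaction to the tricyclic hydroxy ketone F2. Mesylation and elimination (MsCl, Et3N, then DBU) give the ester-free enone F3, and addition of Me2CuLi to F3 gives 17 directly.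

Step 11. Possible failures are kinetic protonation that delivers the axial C14 alcohol, reductive cleavage of the allylic C–O bond, and saturation of the terminal alkene. The fallback sets out from 17 and returns at 18; it separates reduction from stereocontrol. Hydride reduction (NaBH4, MeOH, 0 °C) should give mainly the axial alcohol, the 14-epi alcohol F4, because both faces of the ketone are hindered. Equilibration under Meerwein–Ponndorf–Verley/Oppenauer conditions (Al(Oi-Pr)3, catalytic acetone, i-PrOH/PhMe, 80 °C) should then convert F4 into the more stable equatorial alcohol 18, which lacks the 1,3-diaxial contact with the C16 methyl group.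

Step 5. Possible failures are insufficient facial control at C6 (which shows up as the C6 diastereomer because C3 is fixed) and loss of the tertiary silyl ether in the acidic unmasking. The fallback sets out from 6 and returns at 9; it uses a different diene and a different mode of catalysis and introduces the enone by oxidation. Diels–Alder reaction of 6 with 2-(triisopropylsilyloxy)buta-1,3-diene under a chiral cationic oxazaborolidine (oxazaborolidinium triflimide) Lewis acid catalyst gives the silyl enol ether F5, whose enol ether double bond already marks C9=C10. Saegusa–Ito oxidation (Pd(OAc)2, MeCN, 23 °C) then gives 9 without any acid.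

Further compounds
F1 | step 8 | aldol adduct: 10 with the C16 aldehyde converted to CH(OH)–CH2–C(=O)–C(CH3)=CH–CH3 (E; both C16 epimers) | C=C[C@@](C)(O[Si](CC)(CC)CC)CC[C@@]1(C(O)CC(=O)/C(C)=C/C)CC=C(O[Si](C)(C)C(C)(C)C)C=C1
F2 | step 8 | tricyclic hydroxy ketone: skeleton of 17 with C16–OH in place of C16–CH3 (both C16 epimers) | C=C[C@@](C)(O[Si](CC)(CC)CC)CC[C@@]12C[C@H]3C(O[Si](C)(C)C(C)(C)C)=C[C@@H]1[C@](C)([C@@H]3C)C(=O)CC2O
F3 | step 8 | tricyclic enone: C14 ketone with C15=C16, no ester; C9–OTBS enol ether; C3–OTES | C=C[C@@](C)(O[Si](CC)(CC)CC)CC[C@@]12C[C@H]3C(O[Si](C)(C)C(C)(C)C)=C[C@@H]1[C@](C)([C@@H]3C)C(=O)C=C2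
F4 | step 11 | 14-epi alcohol: C14 epimer of 18 (axial OH, cis to the C16 methyl) | C=C[C@@](C)(O[Si](CC)(CC)CC)CC[C@@]12C[C@H]3C(O[Si](C)(C)C(C)(C)C)=C[C@@H]1[C@](C)([C@@H]3C)[C@@H](O)C[C@H]2C
F5 | step 5 | 1-[(3S)-3-methyl-3-(triethylsilyloxy)pent-4-en-1-yl]-4-(triisopropylsilyloxy)cyclohex-3-ene-1-carbaldehyde (C1 configured as in 9) | C=C[C@@](C)(O[Si](CC)(CC)CC)CC[C@@]1(C=O)CCC(O[Si](C(C)C)(C(C)C)C(C)C)=CC1
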